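**Retrosynthetic overview**
1. The strategy rests on where the ether oxygen sits: on ring B at C2, between C3 (OMe) and C1 (CH2OH), and on ring A at the carbon ortho to the CO2Me carbon. The CH2OH carbon can therefore first be the acyl carbon of an aryl salicylate (depside), and the ring A ester activates its neighbouring carbon for aryl transfer.
2. Last disconnections: the C-prenyl bond on ring A comes from an aromatic Claisen shift of a 1,1-dimethylallyl ether on the adjacent phenol oxygen; before that, CH2OH comes from CO2H.
3. Key disconnection: the diaryl ether C–O bond comes from a Smiles O-to-O aryl migration within depside 15.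
4. The depside comes from ring A phenol 8 (from 3,5-dimethoxytoluene and 2-methylbut-3-yn-2-ol) and ring B silyloxy acid 13 (from o-vanillin) by esterification.
5. Ring order: no ring is built. Both benzene rings are bought, joined as an ester, the link is contracted to the ether, and the prenyl group is moved from O to C last.

Key step: step 11

Remark: the target has no stereocentre and its alkene ends in two identical methyl groups, so nothing stereochemical has to be set. The ring B hydroxy acid is carried as its tert-butyldimethylsilyl ether (13) until the depside is in place.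

**Route**

Step 1
Reactants: 1 3,5-dimethoxytoluene
Product: 3 methyl 2,6-dimethoxy-4-methylbenzoate, via aryllithium 2 (not isolated)
Conditions: n-BuLi, TMEDA, THF, 0 °C to rt; then cannulated into ClCO2Me (3 equiv), THF, −78 °C
Reagents that add atoms: methyl chloroformate, COC(=O)Cl
Why: Directed ortho-lithiation, in which the two methoxy groups together steer the base to the carbon between them, followed by acylation of the hindered aryllithium by inverse addition so that it should stop at the ester.

Step 2
Reactants: 3 methyl 2,6-dimethoxy-4-methylbenzoate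
Product: 4 methyl 2,6-dihydroxy-4-methylbenzoate
Conditions: BBr3 (2.5 equiv), CH2Cl2, −78 to 0 °C; then ice-water
Reagents that add atoms: none
Why: Lewis acid cleavage of aryl methyl ethers, which, assisted by chelation to the ester carbonyl, should be faster than attack on the methyl ester at low temperature.

Step 3
Reactants: 4 methyl 2,6-dihydroxy-4-methylbenzoate; 5 2-methylbut-3-yn-2-ol
Product: 7 methyl 2-hydroxy-4-methyl-6-[(2-methylbut-3-yn-2-yl)oxy]benzoate, via propargylic trifluoroacetate 6 (not isolated)
Conditions: 5 (1.05 equiv), (CF3CO)2O, DBU, MeCN, −5 °C; then added to 4, DBU, CuCl2·2H2O (cat.), MeCN, −5 to 0 °C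
Reagents that add atoms: none
Why: Copper-catalysed propargylic etherification, in which the copper acetylide of 6 ionises and the phenoxide captures the tertiary carbon; one equivalent of electrophile and the lower reactivity of the remaining chelated, more crowded phenol should favour mono-alkylation of the symmetrical diol.

Step 4
Reactants: 7 methyl 2-hydroxy-4-methyl-6-[(2-methylbut-3-yn-2-yl)oxy]benzoate
Product: 8 methyl 2-hydroxy-4-methyl-6-[(2-methylbut-3-en-2-yl)oxy]benzoate
Conditions: H2 (1 atm), Pd/CaCO3 poisoned with Pb(OAc)2, quinoline, EtOAc, rt, stopped at one equivalent of H2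
Reagents that add atoms: none
Why: Lindlar semihydrogenation of the terminal alkyne to the vinyl group, with ester, phenol and aryl ether untouched; the product is kept cold and away from acid.

Step 5
Reactants: 9 o-vanillin (2-hydroxy-3-methoxybenzaldehyde)
Product: 10 5-bromo-2-hydroxy-3-methoxybenzaldehyde
Conditions: Br2, NaOAc, AcOH, rt
Reagents that add atoms: bromine, BrBr
Why: Electrophilic aromatic bromination directed by the phenol to its para carbon, since both ortho carbons are already substituted.

Step 6
Reactants: 10 5-bromo-2-hydroxy-3-methoxybenzaldehyde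
Product: 11 2-hydroxy-3,5-dimethoxybenzaldehyde
Conditions: NaOMe, MeOH, CuCl (cat.), DMF, 110 °C; then acidification
Reagents that add atoms: sodium methoxide, C[O-].[Na+]
Why: Copper-catalysed Ullmann-type methoxylation of the aryl bromide, the same exchange that turns 5-bromovanillin into syringaldehyde; the aldehyde is shielded as part of the phenoxide.

Step 7
Reactants: 11 2-hydroxy-3,5-dimethoxybenzaldehyde
Product: 12 2-[(tert-butyldimethylsilyl)oxy]-3,5-dimethoxybenzaldehyde
Conditions: TBSCl, imidazole, DMF, rt
Reagents that add atoms: tert-butyldimethylsilyl chloride, CC(C)(C)[Si](C)(C)Cl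
Why: Standard silylation of a phenol, giving a fluoride-labile group that can later be removed without hydrogenolysis or acid.

Step 8
Reactants: 12 2-[(tert-butyldimethylsilyl)oxy]-3,5-dimethoxybenzaldehyde
Product: 13 2-[(tert-butyldimethylsilyl)oxy]-3,5-dimethoxybenzoic acid
Conditions: NaClO2, NaH2PO4, 2-methyl-2-butene (excess), t-BuOH/H2O, 0 °C to rt
Reagents that add atoms: sodium chlorite, [Na+].[O-]Cl=O
Why: Pinnick oxidation of the aldehyde to the acid under buffered conditions, with the alkene scavenger removing hypochlorous acid before it can chlorinate the electron-rich ring.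

Step 9
Reactants: 8 methyl 2-hydroxy-4-methyl-6-[(2-methylbut-3-en-2-yl)oxy]benzoate; 13 2-[(tert-butyldimethylsilyl)oxy]-3,5-dimethoxybenzoic acid
Product: 14 2-(methoxycarbonyl)-5-methyl-3-[(2-methylbut-3-en-2-yl)oxy]phenyl 2-[(tert-butyldimethylsilyl)oxy]-3,5-dimethoxybenzoate
Conditions: DCC, DMAP, CH2Cl2, 0 °C to rt
Reagents that add atoms: none
Why: Steglich esterification, in which the acylpyridinium species should be reactive enough to acylate the hydrogen-bonded ring A phenol, while the silyl ether prevents self-condensation of the salicylic acid.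

Step 10
Reactants: 14 silyl-protected depside
Product: 15 2-(methoxycarbonyl)-5-methyl-3-[(2-methylbut-3-en-2-yl)oxy]phenyl 2-hydroxy-3,5-dimethoxybenzoate
Conditions: TBAF, AcOH (1:1), THF, 0 °C
Reagents that add atoms: none
Why: Fluoride desilylation of the aryl silyl ether, buffered with acetic acid so that the phenol and not the reactive phenoxide is released and the aryl ester stays intact.

Step 11
Reactants: 15 depside with free ortho phenol on the acyl ring
Product: 16 2-{2-(methoxycarbonyl)-5-methyl-3-[(2-methylbut-3-en-2-yl)oxy]phenoxy}-3,5-dimethoxybenzoic acid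
Conditions: K2CO3 (dried, 3 equiv), dry DMSO, rt, N2; then cold aqueous citric acid work-up
Reagents that add atoms: none
Why: Carbonate deprotonates the ring B phenol, and the phenoxide adds to the ring A carbon that carries the ester oxygen (ipso attack, 6-exo-trig) to give a spiro benzo-1,3-dioxin-4-one Meisenheimer anion stabilised by the ortho methyl ester; expulsion of the carboxylate then breaks the acyl C–O–aryl bond and leaves the diaryl ether. This is a Smiles rearrangement, an intramolecular nucleophilic aromatic substitution of the kind known for ortho-hydroxy depsides on the way to 2-aryloxybenzoic acids and depsidones. The only ring formed is the transient six-membered spiro ring, which opens again, so no permanent ring and no stereocentre arise. Ipso substitution must outrun ester cleavage and acyl transfer: the six-membered transition state reaches only the ester-activated carbon, dry carbonate in DMSO offers no external nucleophile, the second ring A oxygen is capped as the tertiary allyl ether, and exchanging a phenoxide for a far weaker carboxylate base should make the migration irreversible.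

Step 12
Reactants: 16 diaryl ether acid
Product: 18 methyl 2-[2-(hydroxymethyl)-4,6-dimethoxyphenoxy]-4-methyl-6-[(2-methylbut-3-en-2-yl)oxy]benzoate, via mixed carbonic anhydride 17 (not isolated)
Conditions: i-BuOCOCl, N-methylmorpholine, THF, −15 °C; then NaBH4, H2O, −15 to 0 °C
Reagents that add atoms: none
Why: Mixed-anhydride activation followed by borohydride reduction converts only the free acid to the primary alcohol, because NaBH4 at 0 °C should leave the hindered methyl ester and the alkene alone, whereas borane would hydroborate the vinyl group.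

Step 13
Reactants: 18 diaryl ether benzyl alcohol
Product: 19 methyl 6-[2-(hydroxymethyl)-4,6-dimethoxyphenoxy]-2-hydroxy-4-methyl-3-(3-methylbut-2-en-1-yl)benzoate (target)
Conditions: degassed toluene, sealed tube, 120 °C
Reagents that add atoms: none
Why: Aromatic Claisen [3,3]-sigmatropic rearrangement, in which the 1,1-dimethylallyl group is delivered with allylic transposition as a prenyl group to the only free ortho carbon (the other ortho carbon carries the ester), and tautomerisation of the dienone restores the phenol.

**Compound list**
1 | 3,5-dimethoxytoluene | Cc1cc(OC)cc(OC)c1 | starting material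
2 | 2,6-dimethoxy-4-methylphenyllithium | [Li]c1c(OC)cc(C)cc1OC | intermediate
3 | methyl 2,6-dimethoxy-4-methylbenzoate | COC(=O)c1c(OC)cc(C)cc1OC | intermediate
4 | methyl 2,6-dihydroxy-4-methylbenzoate | COC(=O)c1c(O)cc(C)cc1O | intermediate
5 | 2-methylbut-3-yn-2-ol | CC(C)(O)C#C | starting material
6 | 2-methylbut-3-yn-2-yl trifluoroacetate | CC(C)(OC(=O)C(F)(F)F)C#C | intermediate
7 | methyl 2-hydroxy-4-methyl-6-[(2-methylbut-3-yn-2-yl)oxy]benzoate | COC(=O)c1c(O)cc(C)cc1OC(C)(C)C#C | intermediate
8 | methyl 2-hydroxy-4-methyl-6-[(2-methylbut-3-en-2-yl)oxy]benzoate | COC(=O)c1c(O)cc(C)cc1OC(C)(C)C=C | intermediate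
9 | o-vanillin (2-hydroxy-3-methoxybenzaldehyde) | COc1cccc(C=O)c1O | starting material
10 | 5-bromo-2-hydroxy-3-methoxybenzaldehyde | COc1cc(Br)cc(C=O)c1O | intermediate
11 | 2-hydroxy-3,5-dimethoxybenzaldehyde | COc1cc(OC)c(O)c(C=O)c1 | intermediate
12 | 2-[(tert-butyldimethylsilyl)oxy]-3,5-dimethoxybenzaldehyde | COc1cc(OC)c(O[Si](C)(C)C(C)(C)C)c(C=O)c1 | intermediate
13 | 2-[(tert-butyldimethylsilyl)oxy]-3,5-dimethoxybenzoic acid | COc1cc(OC)c(O[Si](C)(C)C(C)(C)C)c(C(=O)O)c1 | intermediate
14 | 2-(methoxycarbonyl)-5-methyl-3-[(2-methylbut-3-en-2-yl)oxy]phenyl 2-[(tert-butyldimethylsilyl)oxy]-3,5-dimethoxybenzoate | COC(=O)c1c(OC(=O)c2cc(OC)cc(OC)c2O[Si](C)(C)C(C)(C)C)cc(C)cc1OC(C)(C)C=C | intermediate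
15 | 2-(methoxycarbonyl)-5-methyl-3-[(2-methylbut-3-en-2-yl)oxy]phenyl 2-hydroxy-3,5-dimethoxybenzoate | COC(=O)c1c(OC(=O)c2cc(OC)cc(OC)c2O)cc(C)cc1OC(C)(C)C=C | intermediate
16 | 2-{2-(methoxycarbonyl)-5-methyl-3-[(2-methylbut-3-en-2-yl)oxy]phenoxy}-3,5-dimethoxybenzoic acid | COC(=O)c1c(Oc2c(C(=O)O)cc(OC)cc2OC)cc(C)cc1OC(C)(C)C=C | intermediate
17 | isobutyl carbonic mixed anhydride of acid 16 | COC(=O)c1c(Oc2c(C(=O)OC(=O)OCC(C)C)cc(OC)cc2OC)cc(C)cc1OC(C)(C)C=C | intermediate
18 | methyl 2-[2-(hydroxymethyl)-4,6-dimethoxyphenoxy]-4-methyl-6-[(2-methylbut-3-en-2-yl)oxy]benzoate | COC(=O)c1c(Oc2c(CO)cc(OC)cc2OC)cc(C)cc1OC(C)(C)C=C | intermediate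
19 | methyl 6-[2-(hydroxymethyl)-4,6-dimethoxyphenoxy]-2-hydroxy-4-methyl-3-(3-methylbut-2-en-1-yl)benzoate | COC(=O)c1c(Oc2c(CO)cc(OC)cc2OC)cc(C)c(CC=C(C)C)c1O | target

**Totals**
Total step count: 13.
Longest linear sequence: 9 steps (steps 1–4 then 9–13, or equally steps 5–8 then 9–13).

**Steps most likely to fail**

Step 11 (Smiles migration). The aryl transfer may lose to cleavage of the depside ester by adventitious hydroxide, or stall because a single ortho ester activates ring A only moderately. The fallback makes the ether bond intermolecularly and sets out from phenol 8. Ullmann-type coupling of 8 with 2-iodo-3,5-dimethoxybenzaldehyde F1 (from 3,5-dimethoxybenzaldehyde and N-iodosuccinimide) under CuI, picolinic acid and K3PO4 in DMSO, kept at or below 80 °C to spare the tertiary allyl ether, should give methyl 2-(2-formyl-4,6-dimethoxyphenoxy)-4-methyl-6-[(2-methylbut-3-en-2-yl)oxy]benzoate F2. Reduction of the aldehyde with NaBH4 in MeOH at 0 °C brings the material back to the route at 18.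

Step 9 (esterification). Acylation of the chelated, flanked ring A phenol may be too slow, and silyl transfer from the phenol oxygen to the neighbouring carboxyl group of 13 may erode the protection during activation. The fallback changes the acyl donor and sets out from 13. TBAF in THF should free 2-hydroxy-3,5-dimethoxybenzoic acid F3, which acetone with (CF3CO)2O and CF3CO2H should close to 6,8-dimethoxy-2,2-dimethyl-4H-1,3-benzodioxin-4-one F4. The sodium phenoxide of 8 (NaH, THF, 0 °C to rt) should open the dioxinone at its carbonyl with loss of acetone. A buffered quench then delivers the free-phenol depside 15 directly, so that 14 and step 10 are bypassed.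

Step 13 (Claisen shift). On heating, the tertiary allyl group may be lost as isoprene, or migration may start at the ester-bearing ortho carbon and run on to the para position. The fallback installs the prenyl group by direct C-alkylation and sets out from 18. Pd(PPh3)4 with morpholine in THF at rt should remove the allyl group and give methyl 2-hydroxy-6-[2-(hydroxymethyl)-4,6-dimethoxyphenoxy]-4-methylbenzoate F5. Its sodium phenoxide (NaH, 1 equiv, toluene) with prenyl bromide should undergo ortho C-alkylation at the only free ortho carbon, giving the target 19.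

**Further compounds**
F1 | step 11 | 2-iodo-3,5-dimethoxybenzaldehyde | COc1cc(OC)c(I)c(C=O)c1
F2 | step 11 | methyl 2-(2-formyl-4,6-dimethoxyphenoxy)-4-methyl-6-[(2-methylbut-3-en-2-yl)oxy]benzoate | COC(=O)c1c(Oc2c(C=O)cc(OC)cc2OC)cc(C)cc1OC(C)(C)C=C
F3 | step 9 | 2-hydroxy-3,5-dimethoxybenzoic acid | COc1cc(OC)c(O)c(C(=O)O)c1
F4 | step 9 | 6,8-dimethoxy-2,2-dimethyl-4H-1,3-benzodioxin-4-one | COc1cc(OC)c2OC(C)(C)OC(=O)c2c1
F5 | step 13 | methyl 2-hydroxy-6-[2-(hydroxymethyl)-4,6-dimethoxyphenoxy]-4-methylbenzoate | COC(=O)c1c(Oc2c(CO)cc(OC)cc2OC)cc(C)cc1O
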